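**Plan**
- Retrosynthesis: ring C is cut at O1–C2 and C2–C3 (cyclodehydration, benzoylation of an acetyl group). The C4–C4a bond goes back to an O-acetyl group (Fries) and the piperidine to a pyridine. Then C7–O and C8a–O are cut together, and last the C8–C2' bond.
- Enabling feature: in ring A the oxygens on C7 and C8a both stand ortho to C8, the carbon that bears the nitrogen heterocycle. While that heterocycle is still a pyridine, its nitrogen can chelate palladium onto exactly these two C–H bonds. The C5 methoxy group, para to C8, comes in with the arene.
- Forward: Suzuki coupling joins ring A to the pyridine, and the palladium step adds both oxygens as acetates. One acetate is moved to carbon and later supplies C3 and C4. After benzyl protection the pyridine is N-methylated and hydrogenated to the piperidine, and ring C closes last from a 1,3-diketone.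
- Stereochemistry: the only stereocentre, C2' (R), is set by ligand-controlled iridium hydrogenation of the N-methylpyridinium salt. The three steps after it avoid hot acid and strong heating.

Key step: step 2

Assumption: the axially chiral bisphosphine is used as the enantiomer that delivers the R configuration at C2'.

**Step 1**
Reactants: 1 2-bromopyridine; 2 4-methoxyphenylboronic acid
Product: 3 2-(4-methoxyphenyl)pyridine
Conditions: Pd(PPh3)4 (3 mol %), K2CO3, 1,4-dioxane/H2O, 90 °C
Reagents that add atoms: none
Why: Suzuki–Miyaura coupling, in which zerovalent palladium inserts into the activated C–Br bond next to the pyridine nitrogen, the boronate transmetalates and reductive elimination forms the C8–C2' biaryl bond.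

**Step 2**
Reactants: 3 2-(4-methoxyphenyl)pyridine
Product: 5 5-methoxy-2-(pyridin-2-yl)-1,3-phenylene diacetate, via monoacetate 4 (not isolated)
Conditions: Pd(OAc)2 (5 mol %), PhI(OAc)2 (3.0 equiv), AcOH/Ac2O (1:1), 100 °C
Reagents that add atoms: (diacetoxyiodo)benzene, CC(=O)OI(OC(C)=O)c1ccccc1
Why: The pyridine nitrogen binds Pd(OAc)2 and acetate-assisted C–H cleavage at the ortho position gives a five-membered palladacycle of divalent palladium; PhI(OAc)2 oxidises it to a tetravalent palladium acetate, C–O reductive elimination releases monoacetate 4 and returns divalent palladium, and the same cycle then runs at the second ortho C–H bond, so that the C7–O and C8a–O bonds of 5 are both formed. The closest known reaction type is the pyridine-directed, palladium-catalysed ortho C–H acetoxylation of 2-arylpyridines with PhI(OAc)2, which goes on to the 2,6-diacetoxylated arene when the oxidant is in excess and the pyridine has no substituent at C3. No ring of the product is closed (the palladacycle is transient) and no stereocentre is formed. The step needs site selectivity for the two C–H bonds ortho to the pyridyl group over the two ortho to the methoxy group; chelation secures it, because only the former can enter a five-membered metallacycle, and the methoxy group is meta to both reacting positions. Complete double oxidation should follow from three equivalents of oxidant, and Ac2O keeps the products as acetates so that no free phenol meets the oxidant.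

**Step 3**
Reactants: 5 5-methoxy-2-(pyridin-2-yl)-1,3-phenylene diacetate
Product: 7 1-[2,4-dihydroxy-6-methoxy-3-(pyridin-2-yl)phenyl]ethan-1-one, via ketone monoacetate 6 (not isolated)
Conditions: MeSO3H, 70 °C; then MeOH, 60 °C; aq. NaHCO3
Reagents that add atoms: none
Why: Fries rearrangement in a Brønsted acid medium: the only free positions of ring A are two equivalent carbons, each ortho to one ester oxygen, para to the other and ortho to the methoxy group, so intra- and intermolecular acyl transfer give the same ketone, the new carbonyl and the protonated pyridine slow a second acylation, and acid methanolysis removes the acetate left on oxygen.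

**Step 4**
Reactants: 7 1-[2,4-dihydroxy-6-methoxy-3-(pyridin-2-yl)phenyl]ethan-1-one
Product: 8 1-[2,4-bis(benzyloxy)-6-methoxy-3-(pyridin-2-yl)phenyl]ethan-1-one
Conditions: BnBr (2.4 equiv), K2CO3, DMF, 60 °C
Reagents that add atoms: benzyl bromide, BrCc1ccccc1
Why: Williamson ether synthesis, in which both phenoxides are alkylated in warm DMF (the chelated one more slowly) and O-alkylation should outrun quaternisation of the hindered, weakly nucleophilic 2-arylpyridine nitrogen.

**Step 5**
Reactants: 8 1-[2,4-bis(benzyloxy)-6-methoxy-3-(pyridin-2-yl)phenyl]ethan-1-one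
Product: 9 2-[3-acetyl-2,6-bis(benzyloxy)-4-methoxyphenyl]-1-methylpyridin-1-ium trifluoromethanesulfonate
Conditions: MeOTf (1.2 equiv), CH2Cl2, 0 °C to rt
Reagents that add atoms: methyl trifluoromethanesulfonate, COS(=O)(=O)C(F)(F)F
Why: Menshutkin-type N-alkylation, for which MeOTf is small and electrophilic enough to quaternise a 2-arylpyridine whose aryl group is twisted out of plane, while the ketone and the ethers do not react at room temperature.

**Step 6**
Reactants: 9 2-[3-acetyl-2,6-bis(benzyloxy)-4-methoxyphenyl]-1-methylpyridin-1-ium trifluoromethanesulfonate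
Product: 11 1-{2,4-bis(benzyloxy)-6-methoxy-3-[(2R)-1-methylpiperidin-2-yl]phenyl}ethan-1-one, via piperidinium triflate 10 (not isolated)
Conditions: [Ir(cod)Cl]2 (1 mol %), SegPhos (2.2 mol %, the antipode that furnishes (R)-11), Bu4NI (10 mol %), H2 (50 bar), toluene/CH2Cl2 (1:1), 30 °C; then aq. NaOH
Reagents that add atoms: none
Why: Iridium-catalysed asymmetric hydrogenation of a 2-arylpyridinium salt, in which quaternisation removes the aromatic stabilisation and the catalyst-binding lone pair, the iodide supplies the halide ligand that such iridium hydrides need, reduction runs through dihydropyridine and enamine/iminium stages, and the last hydride transfer to C2' of the cyclic iminium ion is face-selective in the pocket of the bisphosphine and sets R; the hindered ketone and the benzyl ethers should not be touched.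

**Step 7**
Reactants: 11 1-{2,4-bis(benzyloxy)-6-methoxy-3-[(2R)-1-methylpiperidin-2-yl]phenyl}ethan-1-one
Product: 12 1-{2,4-dihydroxy-6-methoxy-3-[(2R)-1-methylpiperidin-2-yl]phenyl}ethan-1-one
Conditions: H2 (1 atm), 10% Pd/C, MeOH, rt
Reagents that add atoms: none
Why: Hydrogenolysis of aryl benzyl ethers on palladium is fast at one atmosphere and room temperature, where the hindered aryl ketone and the ring C–N bond of the piperidine (a non-activated tertiary benzylic amine shielded by two ortho substituents) should persist, so C2' is untouched.

**Step 8**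
Reactants: 12 1-{2,4-dihydroxy-6-methoxy-3-[(2R)-1-methylpiperidin-2-yl]phenyl}ethan-1-one; 13 benzoyl chloride
Product: 15 1-{2,4-dihydroxy-6-methoxy-3-[(2R)-1-methylpiperidin-2-yl]phenyl}-3-phenylpropane-1,3-dione, via trilithium polyanion 14 (not isolated)
Conditions: LiN(SiMe3)2 (4.2 equiv), THF, −78 to −10 °C; then 13 (1.05 equiv), −78 °C to rt; 1 M HCl to pH 7
Reagents that add atoms: none
Why: Claisen-type C-benzoylation of a lithium enolate held in a polyanion (the direct variant of the Baker–Venkataraman diketone synthesis): with both phenols already lithium phenoxides the enolate carbon is the most nucleophilic site for the single equivalent of 13, any ester formed at the ortho phenoxide would converge on the same diketone by acyl shift under the excess base, and the non-acidic C2'–H is not affected.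

**Step 9**
Reactants: 15 1-{2,4-dihydroxy-6-methoxy-3-[(2R)-1-methylpiperidin-2-yl]phenyl}-3-phenylpropane-1,3-dione
Product: 17 7-hydroxy-5-methoxy-8-[(2R)-1-methylpiperidin-2-yl]-2-phenyl-4H-chromen-4-one, via cyclic hemiketal 16 (not isolated)
Conditions: conc. HCl, AcOH, 40 °C; then aq. NaHCO3 to pH 8
Reagents that add atoms: none
Why: Acid-catalysed cyclodehydration, the closing stage of a Baker–Venkataraman flavone synthesis: only the hydroxyl ortho to the acyl group can reach the benzoyl carbonyl (6-exo-trig addition to hemiketal 16, then loss of water), so O1 ends up next to C8 and the para hydroxyl stays free as the C7 phenol, while the low temperature and the N-protonated state should leave C2' as set.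

**Compound list**
1 | 2-bromopyridine | Brc1ccccn1 | starting material
2 | 4-methoxyphenylboronic acid | COc1ccc(B(O)O)cc1 | starting material
3 | 2-(4-methoxyphenyl)pyridine | COc1ccc(-c2ccccn2)cc1 | intermediate
4 | 5-methoxy-2-(pyridin-2-yl)phenyl acetate | COc1ccc(-c2ccccn2)c(OC(C)=O)c1 | intermediate
5 | 5-methoxy-2-(pyridin-2-yl)-1,3-phenylene diacetate | COc1cc(OC(C)=O)c(-c2ccccn2)c(OC(C)=O)c1 | intermediate
6 | 4-acetyl-3-hydroxy-5-methoxy-2-(pyridin-2-yl)phenyl acetate | COc1cc(OC(C)=O)c(-c2ccccn2)c(O)c1C(C)=O | intermediate
7 | 1-[2,4-dihydroxy-6-methoxy-3-(pyridin-2-yl)phenyl]ethan-1-one | COc1cc(O)c(-c2ccccn2)c(O)c1C(C)=O | intermediate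
8 | 1-[2,4-bis(benzyloxy)-6-methoxy-3-(pyridin-2-yl)phenyl]ethan-1-one | COc1cc(OCc2ccccc2)c(-c2ccccn2)c(OCc2ccccc2)c1C(C)=O | intermediate
9 | 2-[3-acetyl-2,6-bis(benzyloxy)-4-methoxyphenyl]-1-methylpyridin-1-ium trifluoromethanesulfonate | COc1cc(OCc2ccccc2)c(-c2cccc[n+]2C)c(OCc2ccccc2)c1C(C)=O.[O-]S(=O)(=O)C(F)(F)F | intermediate
10 | (2R)-2-[3-acetyl-2,6-bis(benzyloxy)-4-methoxyphenyl]-1-methylpiperidin-1-ium trifluoromethanesulfonate | COc1cc(OCc2ccccc2)c([C@H]2CCCC[NH+]2C)c(OCc2ccccc2)c1C(C)=O.[O-]S(=O)(=O)C(F)(F)F | intermediate
11 | 1-{2,4-bis(benzyloxy)-6-methoxy-3-[(2R)-1-methylpiperidin-2-yl]phenyl}ethan-1-one | COc1cc(OCc2ccccc2)c([C@H]2CCCCN2C)c(OCc2ccccc2)c1C(C)=O | intermediate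
12 | 1-{2,4-dihydroxy-6-methoxy-3-[(2R)-1-methylpiperidin-2-yl]phenyl}ethan-1-one | COc1cc(O)c([C@H]2CCCCN2C)c(O)c1C(C)=O | intermediate
13 | benzoyl chloride | O=C(Cl)c1ccccc1 | starting material
14 | trilithium salt of 12 (lithium enolate of the acetyl group and both lithium phenoxides) | [Li+].[Li+].[Li+].COc1cc([O-])c([C@H]2CCCCN2C)c([O-])c1C(=C)[O-] | intermediate
15 | 1-{2,4-dihydroxy-6-methoxy-3-[(2R)-1-methylpiperidin-2-yl]phenyl}-3-phenylpropane-1,3-dione | COc1cc(O)c([C@H]2CCCCN2C)c(O)c1C(=O)CC(=O)c1ccccc1 | intermediate
16 | 2,7-dihydroxy-5-methoxy-8-[(2R)-1-methylpiperidin-2-yl]-2-phenyl-2,3-dihydro-4H-chromen-4-one (both C2 epimers) | COc1cc(O)c([C@H]2CCCCN2C)c2OC(O)(c3ccccc3)CC(=O)c12 | intermediate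
17 | 7-hydroxy-5-methoxy-8-[(2R)-1-methylpiperidin-2-yl]-2-phenyl-4H-chromen-4-one | COc1cc(O)c([C@H]2CCCCN2C)c2oc(-c3ccccc3)cc(=O)c12 | target

**Step count**
Total steps: 9. Longest linear sequence: 9 steps (from 1 or 2 to 17).

**Steps most likely to fail**

Step 6. The hydrogenation may be slow or incomplete and the facial discrimination weak, because the pyridinium carbon is shielded by an aryl group with two ortho substituents and the nitrogen carries methyl, not the benzyl group on which most precedent rests. Fallback: racemic reduction and classical resolution, setting out from 9. Hydrogenation over PtO2 (H2 3 bar, MeOH, rt, stopped after three equivalents of hydrogen; aq. NaOH) should give racemic 1-{2,4-bis(benzyloxy)-6-methoxy-3-(1-methylpiperidin-2-yl)phenyl}ethan-1-one F1. Crystallisation with O,O'-di-p-toluoyltartaric acid (whichever enantiomer precipitates 11) from ethanol should then give the salt of the R base, (R)-amine di-p-toluoyltartrate F2. Aqueous NaOH frees the base, and the route is rejoined at 11.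

Step 9. The configuration at C2' may erode through reversible, acid-promoted ionisation of the benzylic C–N bond, since this carbon is flanked by two ring oxygens; if the acid is kept mild enough to prevent that, the dehydration may stall at the hemiketal. Fallback: a base-mediated one-pot Baker–Venkataraman flavone synthesis, setting out from 12. Treatment with 13 (3 equiv) and DBU in pyridine at 80 °C should O-benzoylate both phenols, shift the ortho benzoyl group to carbon and close the ring without strong acid and with the phenols masked. This should give 5-methoxy-8-[(2R)-1-methylpiperidin-2-yl]-4-oxo-2-phenyl-4H-chromen-7-yl benzoate F3. Methanolysis (K2CO3, MeOH, rt) then removes the benzoate and gives the target 17.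

Step 3. Acyl transfer may be incomplete, or the ring may be acetylated twice, because the molecule carries a second acetyl equivalent, the remaining ring position stays activated and the protonated pyridine slows the first acylation. Fallback: deacetylation followed by Houben–Hoesch acylation, setting out from 5. Methanolysis (K2CO3, MeOH, rt) should give 5-methoxy-2-(pyridin-2-yl)benzene-1,3-diol F4. Reaction with MeCN, ZnCl2 and HCl gas in Et2O at 0 °C should give 1-[2,4-dihydroxy-6-methoxy-3-(pyridin-2-yl)phenyl]ethan-1-iminium chloride F5, whose positive charge stops a second acylation. Hydrolysis in water at 90 °C then gives 7.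

**Further compounds**
F1 | step 6 | racemic 1-{2,4-bis(benzyloxy)-6-methoxy-3-(1-methylpiperidin-2-yl)phenyl}ethan-1-one | COc1cc(OCc2ccccc2)c(C2CCCCN2C)c(OCc2ccccc2)c1C(C)=O
F2 | step 6 | (R)-amine di-p-toluoyltartrate (1:1 salt of 11 with one enantiomer of 2,3-bis(4-methylbenzoyloxy)butanedioic acid; the structure does not show the hand of the acid) | COc1cc(OCc2ccccc2)c([C@H]2CCCCN2C)c(OCc2ccccc2)c1C(C)=O.OC(=O)C(OC(=O)c1ccc(C)cc1)C(OC(=O)c1ccc(C)cc1)C(O)=O
F3 | step 9 | 5-methoxy-8-[(2R)-1-methylpiperidin-2-yl]-4-oxo-2-phenyl-4H-chromen-7-yl benzoate | COc1cc(OC(=O)c3ccccc3)c([C@H]2CCCCN2C)c2oc(-c3ccccc3)cc(=O)c12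
F4 | step 3 | 5-methoxy-2-(pyridin-2-yl)benzene-1,3-diol | COc1cc(O)c(-c2ccccn2)c(O)c1
F5 | step 3 | 1-[2,4-dihydroxy-6-methoxy-3-(pyridin-2-yl)phenyl]ethan-1-iminium chloride | COc1cc(O)c(-c2ccccn2)c(O)c1C(C)=[NH2+].[Cl-]
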